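the same everywhere: gas phase 200 mM (held)
- Wednesday's: solid substrate 0.74 M; run made earlier
- Saturday's: solid substrate 1.2 M; run made earlier
- flask: solid substrate 0.53 M; time 30 h

| run | time / h | target / % |
|---|---|---|
| Wednesday's | 2.50 | 15.9 |
| Wednesday's | 6.00 | 49.4 |
| Wednesday's | 12.0 | 52.5 |
| Wednesday's | 20.0 | 51.6 |
| Saturday's | 2.50 | 11.5 |
| Saturday's | 6.00 | 32.7 |
| Saturday's | 12.0 | 56.2 |
| Saturday's | 20.0 | 56.6 |

(each reading ± 1 percentage point)

- solid substrate is a solid; its amount is given per volume of the solution
- at the start none of the gas phase is in solution
- at the start none of the solid substrate is in solution

- ochre: doubling the saturation concentration of gas phase, all else as stated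
- violet: doubling the transfer coefficient of the gas phase, all else as stated
- blue: doubling the solubility of the solid substrate, all else as stated
- grey: doubling the dissolution coefficient of the solid substrate, all else as stated

1. how much target there is at 30 h, in percent of the solid substrate charged
2. concentration of dissolved gas in solution at 8.0 h, in percent of saturation
3. the change that raises the amount of target at 30 h, in percent of the solid substrate charged most ("none" if none brings more than 2 percentage points) (ochre / violet / blue / grey / none)
4. amount of target at 30 h, in percent of the solid substrate charged, after violet

1. Read the early times first. Between 2.50 h and 6.00 h the target grows by 0.0708 M h⁻¹ in Wednesday's run and by 0.0727 M h⁻¹ in Saturday's run, the same within scatter, although Saturday's charge is larger.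

2. Compare the ends. The last two readings of Wednesday's run average 0.385 M, a share of 52.0%. The last two readings of Saturday's run average 0.677 M, a share of 56.4%.

3. Define m, the marginal share (differential selectivity), as the extra target at the plateau per extra charge between two runs under the same gas: 63.4%. Saturday's readings end at the larger share because m, as read, exceeds Wednesday's share.

4. Reckon this flask from Wednesday's run by removing charge at m. That gives 0.252 M, or 47.6% of the charge. The readings show no dissolved gas, so watch that separately.

5. Set the forecast beside this. It gives 48%, 96% of saturation at 8.0 h, ochre as the best change, and 57% after violet. Its ground for the saturation is that “dissolved gas has recovered to near saturation”.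

6. Record the result. This flask gives 51.1%, which is 3.5 percentage points above the reckoning in step 4. Dissolved gas stands at 46.7% of saturation at 8.0 h; at 15.0 h this flask holds 0.138 M of dissolved gas against 1.05 M of dormant form. The best change is ochre, gaining 16 points, and violet gives 63.8%.

    gas phase ⇌ dissolved gas, rate k1*(csat - [dissolved gas]) (kL = 0.0140 min⁻¹)
    starting material + dissolved gas → target (k = 0.270 L mol⁻¹ min⁻¹)
    starting material → side product (k = 0.0100 min⁻¹)
    solid substrate ⇌ starting material, rate k4*(cs4 - [starting material]) while solid is left; crystals form when [starting material] > cs4 (solubility = 0.220 M, k = 0.0190 min⁻¹)
    dissolved gas ⇌ dormant form (K = 8.30, k = 0.0700 min⁻¹)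
    starting material → decomposition product (k = 2.50 × 10⁻⁶ min⁻¹)

7. Use m once more. Start from this flask's 0.271 M of target and add charge at m up to 2.1 M. That gives 1.27 M, or 60.5% of that charge, and the flask with 2.1 M gives 59.3%.

Readings and results stem from a simulated flask from invented constants; scatter was added.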